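The target is disconnected by a [3+3] annulation that fuses the 2,3-dimethyl-2,3-dihydropyran-4-one ring onto an aromatic dihydrocoumarin before the carbocycle is dearomatised. In one pot, chiral-pool acid chloride 16 acylates C8 of lactone 15, a 5,7-dimethoxy-4-propyldihydrocoumarin (Friedel–Crafts), AlCl3 unmasks only the chelated 7-oxygen, and this phenoxide displaces the secondary mesylate with inversion: the aryl–C(=O) and O–CH(CH3) bonds and the cis-(2R,3S) pair arise together. The step exploits the O1–C8a–C8(H)–C7–O7 edge of the benzene ring, where C8 is the only accessible nucleophilic carbon and O7 its only oxygen neighbour that can be freed. Lavandulyl (Negishi coupling) and prenyl (dearomative allylation, quaternary centre) follow; a late demethylation unveils the enolic triketone.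

Key step: step 10

Remark: the target is treated as the 5-hydroxy-4,7-dioxo tautomer drawn; its other enol forms are the same compound.
Remark: the facial sense of the chiral palladium catalyst in step 13 cannot be predicted with confidence; the enantiomer of the ligand is chosen so that the 8S epimer 25 prevails.
Remark: the quaternary centre is labelled 8S in 25 and 8R in 26 only because the priorities of its neighbours change; the spatial arrangement is the same.

Step 1
Reactants: 1 (4S)-4-benzyl-1,3-oxazolidin-2-one; 2 3-methylbut-2-enoyl chloride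
Product: 3 (4S)-4-benzyl-3-(3-methylbut-2-enoyl)-1,3-oxazolidin-2-one
Conditions: n-BuLi, THF, −78 °C; then 2, −78 to 0 °C
Reagents that add atoms: none
Why: N-acylation of the lithiated oxazolidinone by the acid chloride creates no stereocentre and provides the imide for an auxiliary-controlled Evans alkylation.

Step 2
Reactants: 3 (4S)-4-benzyl-3-(3-methylbut-2-enoyl)-1,3-oxazolidin-2-one; 4 1-bromo-3-methylbut-2-ene
Product: 5 (4S)-4-benzyl-3-[(2S)-5-methyl-2-(prop-1-en-2-yl)hex-4-enoyl]-1,3-oxazolidin-2-one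
Conditions: NaN(SiMe3)2, THF, −78 °C; then 4, −78 to −40 °C
Reagents that add atoms: none
Why: γ-Deprotonation gives the chelated sodium (Z)-dienolate, which is alkylated at its α-carbon on the face opposite the benzyl group (Evans deconjugative alkylation), so the future lavandulyl stereocentre is set as 2S under auxiliary control while the alkene moves into the isopropenyl position.

Step 3
Reactants: 5 (4S)-4-benzyl-3-[(2S)-5-methyl-2-(prop-1-en-2-yl)hex-4-enoyl]-1,3-oxazolidin-2-one
Product: 6 (2S)-5-methyl-2-(prop-1-en-2-yl)hex-4-en-1-ol, (S)-lavandulol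
Conditions: LiBH4, MeOH (1 equiv), Et2O, 0 °C
Reagents that add atoms: none
Why: Reductive cleavage of the N-acyl oxazolidinone by LiBH4 gives the primary alcohol without epimerising the α-stereocentre or touching the two alkenes, and the auxiliary is recovered.

Step 4
Reactants: 6 (2S)-5-methyl-2-(prop-1-en-2-yl)hex-4-en-1-ol
Product: 7 (3S)-3-(iodomethyl)-2,6-dimethylhepta-1,5-diene, (S)-lavandulyl iodide
Conditions: I2, PPh3, imidazole, CH2Cl2, 0 °C to rt
Reagents that add atoms: iodine, II
Why: Appel-type iodination converts the primary alcohol into the iodide by SN2 at CH2, leaving the adjacent stereocentre and both alkenes untouched.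

Step 5
Reactants: 8 tert-butyl (3S)-3-hydroxybutanoate
Product: 9 tert-butyl (2S,3S)-3-hydroxy-2-methylbutanoate
Conditions: LiN(i-Pr)2 (2.2 equiv), THF, −50 to −20 °C; then MeI, DMPU, −50 to −20 °C
Reagents that add atoms: iodomethane, CI
Why: Fráter–Seebach alkylation, in which the lithium-chelated alkoxide enolate dianion is methylated on the face anti to the C3 methyl group, sets C2 as S and gives the anti (2S,3S) hydroxy ester.

Step 6
Reactants: 9 tert-butyl (2S,3S)-3-hydroxy-2-methylbutanoate
Product: 10 tert-butyl (2S,3S)-2-methyl-3-[(methylsulfonyl)oxy]butanoate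
Conditions: CH3SO2Cl, Et3N, CH2Cl2, −10 °C
Reagents that add atoms: methanesulfonyl chloride, CS(=O)(=O)Cl
Why: Sulfonylation forms only an O–S bond, so C3 keeps its S configuration, and the weakly acidic tert-butyl ester should not eliminate with Et3N at low temperature.

Step 7
Reactants: 10 tert-butyl (2S,3S)-2-methyl-3-[(methylsulfonyl)oxy]butanoate
Product: 11 (2S,3S)-2-methyl-3-[(methylsulfonyl)oxy]butanoic acid
Conditions: CF3CO2H, CH2Cl2, 0 °C to rt
Reagents that add atoms: none
Why: Acidolysis of the tert-butyl ester (loss of 2-methylpropene) frees the acid under conditions in which the β-mesylate cannot undergo base-induced elimination.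

Step 8
Reactants: 12 3,5-dimethoxyphenol; 13 (2E)-hex-2-enal
Product: 14 (4R)-5,7-dimethoxy-4-propyl-3,4-dihydro-2H-chromen-2-ol (lactol, both C2 epimers)
Conditions: (S)-α,α-diphenylprolinol trimethylsilyl ether (20 mol%), PhCO2H (20 mol%), toluene, 0 °C, 12 in excess
Reagents that add atoms: none
Why: Iminium-ion catalysed Friedel–Crafts alkylation with hemiacetal trapping, in which an ortho carbon of the phenol (C2 and C6 are equivalent, C4 is flanked by two methoxy groups) adds to the β-carbon of the (E)-iminium ion on the face anti to the diphenyl(silyloxy)methyl group of the catalyst, sets C4 as R.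

Step 9
Reactants: 14 (4R)-5,7-dimethoxy-4-propyl-3,4-dihydro-2H-chromen-2-ol
Product: 15 (4R)-5,7-dimethoxy-4-propyl-3,4-dihydro-2H-chromen-2-one
Conditions: TEMPO (10 mol%), PhI(OAc)2, CH2Cl2, rt
Reagents that add atoms: none
Why: Oxoammonium (TEMPO) oxidation of the lactol to the lactone removes the anomeric mixture, and the benzylic C4 stereocentre is not enolisable.

Step 10
Reactants: 11 (2S,3S)-2-methyl-3-[(methylsulfonyl)oxy]butanoic acid; 15 (4R)-5,7-dimethoxy-4-propyl-3,4-dihydro-2H-chromen-2-one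
Product: 19 (4R,8R,9S)-5-methoxy-8,9-dimethyl-4-propyl-3,4,8,9-tetrahydro-2H,10H-pyrano[2,3-f]chromene-2,10-dione, via acyl chloride 16 (not isolated), via methoxy ketone 17 (not isolated), via hydroxy ketone 18 (not isolated)
Conditions: (COCl)2, DMF (cat.), CH2Cl2, 0 °C to rt, then volatiles removed; 15, AlCl3 (4 equiv), CH2Cl2, −20 °C to rt; then aq. K2CO3, potassium sodium tartrate (KNaC4H4O6), Bu4NHSO4 (cat.), 0 °C to rt, same flask
Reagents that add atoms: none
Why: The acid chloride made in the flask acylates 15 at C8 (Friedel–Crafts), excess AlCl3 then cleaves the methyl ether that is chelated to the new ketone, and after basification the freed 7-phenoxide displaces the secondary mesylate intramolecularly (SN2). The closest known reaction type is the chromanone synthesis from phenol ethers and β-halo or β-sulfonyloxy acyl chlorides by acylation and base-induced ring closure, with the Mitsunobu cyclisation of o-hydroxyaryl β-hydroxy ketones as the model for clean inversion. The dihydropyranone ring closes in a 6-exo-tet mode. No prochiral atom is involved: C9 keeps the 2S configuration of the acid and C8 becomes R because the 3S mesylate carbon is inverted, so the anti acid gives the cis-dimethyl ring. The step needs C8 over C6 and O7 over the other oxygens, which the substrate secures because C6 lies between two methoxy groups whereas C8 is para to the 5-methoxy group, and because only the 7-methoxy group is chelated to the C8 ketone while O1 stays tied in the lactone. Substitution must outrun elimination of the mesylate, which the low α-acidity of the o-oxidoaryl ketone and the six-membered transition state should favour.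

Step 11
Reactants: 19 (4R,8R,9S)-5-methoxy-8,9-dimethyl-4-propyl-3,4,8,9-tetrahydro-2H,10H-pyrano[2,3-f]chromene-2,10-dione
Product: 20 (4R,8R,9S)-6-bromo-5-methoxy-8,9-dimethyl-4-propyl-3,4,8,9-tetrahydro-2H,10H-pyrano[2,3-f]chromene-2,10-dione
Conditions: N-bromosuccinimide, MeCN, 0 °C, dark
Reagents that add atoms: N-bromosuccinimide, O=C1CCC(=O)N1Br
Why: Electrophilic aromatic bromination occurs at C6, the only aromatic C–H left, which is activated by two flanking alkoxy groups, while the ketone α-position should not be brominated in the absence of acid or base.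

Step 12
Reactants: 7 (3S)-3-(iodomethyl)-2,6-dimethylhepta-1,5-diene; 20 (4R,8R,9S)-6-bromo-5-methoxy-8,9-dimethyl-4-propyl-3,4,8,9-tetrahydro-2H,10H-pyrano[2,3-f]chromene-2,10-dione
Product: 22 (4R,8R,9S)-5-methoxy-8,9-dimethyl-6-[(2R)-5-methyl-2-(prop-1-en-2-yl)hex-4-en-1-yl]-4-propyl-3,4,8,9-tetrahydro-2H,10H-pyrano[2,3-f]chromene-2,10-dione, via alkylzinc iodide 21 (not isolated)
Conditions: 7, Zn dust, LiCl, THF, 35 °C; then 20, Pd(OAc)2 (3 mol%), CPhos (6 mol%), THF/toluene, rt to 45 °C
Reagents that add atoms: none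
Why: Negishi sp3–sp2 coupling, in which zinc inserts into the primary iodide and the zerovalent palladium/biarylphosphine catalyst couples the alkylzinc iodide with the di-ortho-alkoxy aryl bromide, tolerates ketone and lactone, leaves the lavandulyl stereocentre (β to zinc) untouched and suppresses β-hydride elimination through the ligand.

Step 13
Reactants: 22 (4R,8R,9S)-5-methoxy-8,9-dimethyl-6-[(2R)-5-methyl-2-(prop-1-en-2-yl)hex-4-en-1-yl]-4-propyl-3,4,8,9-tetrahydro-2H,10H-pyrano[2,3-f]chromene-2,10-dione; 23 3-methylbut-2-en-1-yl acetate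
Product: 25 (3R)-3-{(2R,3S,8S)-7-methoxy-2,3-dimethyl-8-[(2R)-5-methyl-2-(prop-1-en-2-yl)hex-4-en-1-yl]-8-(3-methylbut-2-en-1-yl)-4,5-dioxo-3,4,5,8-tetrahydro-2H-chromen-6-yl}hexanoic acid, via dicaesium salt 24 (not isolated)
Conditions: CsOH·H2O (2.0 equiv), THF/H2O, 0 °C, then dried by toluene azeotrope below 30 °C; Pd2(dba)3·CHCl3 (2.5 mol%), DACH-phenyl ligand (N,N′-(trans-cyclohexane-1,2-diyl)bis[2-(diphenylphosphanyl)benzamide], 7.5 mol%, whichever enantiomer gives the 8S product), 23, THF, 0 °C to rt; AcOH work-up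
Reagents that add atoms: caesium hydroxide, [Cs+].[OH-]
Why: Hydroxide opens the aryl lactone to a phenoxide–carboxylate, and Tsuji–Trost allylation by the π-prenylpalladium complex at its CH2 terminus on the fully substituted carbon para to the phenoxide (C6 of 22, flanked by two alkoxy groups) dearomatises the ring as known for phloroglucinol-type phenoxides, the chiral ligand being relied on to select one face of the unsymmetrical phenoxide and so set the quaternary centre.

Step 14
Reactants: 25 (3R)-3-{(2R,3S,8S)-7-methoxy-2,3-dimethyl-8-[(2R)-5-methyl-2-(prop-1-en-2-yl)hex-4-en-1-yl]-8-(3-methylbut-2-en-1-yl)-4,5-dioxo-3,4,5,8-tetrahydro-2H-chromen-6-yl}hexanoic acid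
Product: 26 (3R)-3-{(2R,3S,8R)-5-hydroxy-2,3-dimethyl-8-[(2R)-5-methyl-2-(prop-1-en-2-yl)hex-4-en-1-yl]-8-(3-methylbut-2-en-1-yl)-4,7-dioxo-3,4,7,8-tetrahydro-2H-chromen-6-yl}hexanoic acid (CNP0266113.2)
Conditions: LiCl (10 equiv), DMSO, 100 °C; cold dilute aq. HCl work-up
Reagents that add atoms: none
Why: Chloride-mediated SN2 demethylation (Krapcho-type) of the vinylogous methyl ester created by the dearomatisation frees the enol, which tautomerises to the chelated 5-hydroxy-4,7-dioxo form, while the secondary O–CH of the dihydropyranone should not be attacked and no base strong enough to enolise C3 is present.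

Compound list
1 | (4S)-4-benzyl-1,3-oxazolidin-2-one | O=C1N[C@@H](Cc2ccccc2)CO1 | starting material
2 | 3-methylbut-2-enoyl chloride | CC(C)=CC(Cl)=O | starting material
3 | (4S)-4-benzyl-3-(3-methylbut-2-enoyl)-1,3-oxazolidin-2-one | CC(C)=CC(=O)N1[C@@H](Cc2ccccc2)COC1=O | intermediate
4 | 1-bromo-3-methylbut-2-ene | CC(C)=CCBr | starting material
5 | (4S)-4-benzyl-3-[(2S)-5-methyl-2-(prop-1-en-2-yl)hex-4-enoyl]-1,3-oxazolidin-2-one | C=C(C)[C@H](CC=C(C)C)C(=O)N1[C@@H](Cc2ccccc2)COC1=O | intermediate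
6 | (2S)-5-methyl-2-(prop-1-en-2-yl)hex-4-en-1-ol, (S)-lavandulol | C=C(C)[C@H](CC=C(C)C)CO | intermediate
7 | (3S)-3-(iodomethyl)-2,6-dimethylhepta-1,5-diene | C=C(C)[C@H](CC=C(C)C)CI | intermediate
8 | tert-butyl (3S)-3-hydroxybutanoate | C[C@H](O)CC(=O)OC(C)(C)C | starting material
9 | tert-butyl (2S,3S)-3-hydroxy-2-methylbutanoate | C[C@H](O)[C@H](C)C(=O)OC(C)(C)C | intermediate
10 | tert-butyl (2S,3S)-2-methyl-3-[(methylsulfonyl)oxy]butanoate | C[C@H](OS(C)(=O)=O)[C@H](C)C(=O)OC(C)(C)C | intermediate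
11 | (2S,3S)-2-methyl-3-[(methylsulfonyl)oxy]butanoic acid | C[C@H](OS(C)(=O)=O)[C@H](C)C(=O)O | intermediate
12 | 3,5-dimethoxyphenol | COc1cc(O)cc(OC)c1 | starting material
13 | (2E)-hex-2-enal | CCC/C=C/C=O | starting material
14 | (4R)-5,7-dimethoxy-4-propyl-3,4-dihydro-2H-chromen-2-ol (both C2 epimers) | CCC[C@@H]1CC(O)Oc2cc(OC)cc(OC)c21 | intermediate
15 | (4R)-5,7-dimethoxy-4-propyl-3,4-dihydro-2H-chromen-2-one | CCC[C@@H]1CC(=O)Oc2cc(OC)cc(OC)c21 | intermediate
16 | (2S,3S)-2-methyl-3-[(methylsulfonyl)oxy]butanoyl chloride | C[C@H](OS(C)(=O)=O)[C@H](C)C(Cl)=O | intermediate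
17 | (4R)-5,7-dimethoxy-8-{(2S,3S)-2-methyl-3-[(methylsulfonyl)oxy]butanoyl}-4-propyl-3,4-dihydro-2H-chromen-2-one | CCC[C@@H]1CC(=O)Oc2c(C(=O)[C@@H](C)[C@H](C)OS(C)(=O)=O)c(OC)cc(OC)c21 | intermediate
18 | (4R)-7-hydroxy-5-methoxy-8-{(2S,3S)-2-methyl-3-[(methylsulfonyl)oxy]butanoyl}-4-propyl-3,4-dihydro-2H-chromen-2-one | CCC[C@@H]1CC(=O)Oc2c(C(=O)[C@@H](C)[C@H](C)OS(C)(=O)=O)c(O)cc(OC)c21 | intermediate
19 | (4R,8R,9S)-5-methoxy-8,9-dimethyl-4-propyl-3,4,8,9-tetrahydro-2H,10H-pyrano[2,3-f]chromene-2,10-dione | CCC[C@@H]1CC(=O)Oc2c3C(=O)[C@@H](C)[C@@H](C)Oc3cc(OC)c21 | intermediate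
20 | (4R,8R,9S)-6-bromo-5-methoxy-8,9-dimethyl-4-propyl-3,4,8,9-tetrahydro-2H,10H-pyrano[2,3-f]chromene-2,10-dione | CCC[C@@H]1CC(=O)Oc2c3C(=O)[C@@H](C)[C@@H](C)Oc3c(Br)c(OC)c21 | intermediate
21 | iodido[(2S)-5-methyl-2-(prop-1-en-2-yl)hex-4-en-1-yl]zinc | C=C(C)[C@H](CC=C(C)C)C[Zn]I | intermediate
22 | (4R,8R,9S)-5-methoxy-8,9-dimethyl-6-[(2R)-5-methyl-2-(prop-1-en-2-yl)hex-4-en-1-yl]-4-propyl-3,4,8,9-tetrahydro-2H,10H-pyrano[2,3-f]chromene-2,10-dione | CCC[C@@H]1CC(=O)Oc2c3C(=O)[C@@H](C)[C@@H](C)Oc3c(C[C@@H](CC=C(C)C)C(C)=C)c(OC)c21 | intermediate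
23 | 3-methylbut-2-en-1-yl acetate | CC(C)=CCOC(C)=O | starting material
24 | dicaesium (3R)-3-{(2R,3S)-7-methoxy-2,3-dimethyl-8-[(2R)-5-methyl-2-(prop-1-en-2-yl)hex-4-en-1-yl]-5-oxido-4-oxo-3,4-dihydro-2H-chromen-6-yl}hexanoate | CCC[C@H](CC(=O)[O-])c1c([O-])c2C(=O)[C@@H](C)[C@@H](C)Oc2c(C[C@@H](CC=C(C)C)C(C)=C)c1OC.[Cs+].[Cs+] | intermediate
25 | (3R)-3-{(2R,3S,8S)-7-methoxy-2,3-dimethyl-8-[(2R)-5-methyl-2-(prop-1-en-2-yl)hex-4-en-1-yl]-8-(3-methylbut-2-en-1-yl)-4,5-dioxo-3,4,5,8-tetrahydro-2H-chromen-6-yl}hexanoic acid | C=C(C)[C@H](CC=C(C)C)C[C@@]1(CC=C(C)C)C(OC)=C([C@H](CCC)CC(=O)O)C(=O)C2=C1O[C@H](C)[C@H](C)C2=O | intermediate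
26 | (3R)-3-{(2R,3S,8R)-5-hydroxy-2,3-dimethyl-8-[(2R)-5-methyl-2-(prop-1-en-2-yl)hex-4-en-1-yl]-8-(3-methylbut-2-en-1-yl)-4,7-dioxo-3,4,7,8-tetrahydro-2H-chromen-6-yl}hexanoic acid | C=C(C)[C@H](CC=C(C)C)C[C@@]1(CC=C(C)C)C(=O)C([C@H](CCC)CC(=O)O)=C(O)C2=C1O[C@H](C)[C@H](C)C2=O | target

Total step count: 14. Longest linear sequence: 8 steps (steps 5, 6, 7, 10, 11, 12, 13, 14, from 8 to 26).

Steps most likely to fail

Step 10. The mesylate may be lost by elimination, under the Lewis acid or by an E1cB pathway after basification, faster than it is displaced, which would erase the configuration at C8 and C9. The branched acyl chloride may also acylate sluggishly. The fallback sets out from 15 and comes back at 19. Friedel–Crafts acylation of 15 with (2E)-2-methylbut-2-enoyl chloride and AlCl3 in CH2Cl2, with the same chelation-assisted 7-O-demethylation, gives the enone phenol F1. F1 is then cyclised with (−)-quinine in chlorobenzene at 10 to 15 °C. This amine-mediated intramolecular oxa-Michael addition with kinetic protonation is known for 7-hydroxy-8-(2-methylbut-2-enoyl)coumarins to give the cis-(2R,3S)-dimethylchromanone, and it delivers 19 in two operations in place of one.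

Step 13. Allylation may take place at oxygen instead of at the hindered, fully substituted para carbon, and the chiral palladium complex may discriminate the two faces of the phenoxide poorly. The fallback sets out from 22 and comes back at 26. Lactone 22 is opened with NaOMe (1 equiv) in MeOH/THF at −20 °C to the phenol methyl ester F2. O-Alkylation with 1-bromo-3-methylbut-2-ene and K2CO3 in acetone gives the aryl prenyl ether F3. Heating in toluene at 110 °C moves the prenyl group by an ortho-Claisen shift followed by a Cope shift to the para carbon, giving the dienone methyl ester F4 together with its C8 epimer F5, which are separated by chromatography. LiI in EtOAc at reflux then cleaves both O-methyl groups of F4 and gives 26.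

Step 14. The hot nucleophilic demethylation may epimerise C3 or open the dihydropyranone ring by β-elimination and non-selective re-closure. The fallback sets out from 20 and comes back at 26. Bromide 20 is demethylated with BBr3 in CH2Cl2 at −78 to 0 °C, while no alkene is present, to the bromophenol F6. Negishi coupling with 21 as in step 12, with one further equivalent of 21 consumed by the phenol, gives the lavandulyl phenol F7. CsOH (3 equiv) then opens the lactone, and the palladium-catalysed prenylation of step 13, now at a carbon ortho to a phenoxide and with the ligand of the handedness that delivers the drawn C8 configuration, gives 26 directly without a late demethylation.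

Further compounds
F1 | step 10 | (4R)-7-hydroxy-5-methoxy-8-[(2E)-2-methylbut-2-enoyl]-4-propyl-3,4-dihydro-2H-chromen-2-one | CCC[C@@H]1CC(=O)Oc2c(C(=O)/C(C)=C/C)c(O)cc(OC)c21
F2 | step 13 | methyl (3R)-3-{(2R,3S)-5-hydroxy-7-methoxy-2,3-dimethyl-8-[(2R)-5-methyl-2-(prop-1-en-2-yl)hex-4-en-1-yl]-4-oxo-3,4-dihydro-2H-chromen-6-yl}hexanoate | CCC[C@H](CC(=O)OC)c1c(O)c2C(=O)[C@@H](C)[C@@H](C)Oc2c(C[C@@H](CC=C(C)C)C(C)=C)c1OC
F3 | step 13 | methyl (3R)-3-{(2R,3S)-7-methoxy-2,3-dimethyl-5-[(3-methylbut-2-en-1-yl)oxy]-8-[(2R)-5-methyl-2-(prop-1-en-2-yl)hex-4-en-1-yl]-4-oxo-3,4-dihydro-2H-chromen-6-yl}hexanoate | CCC[C@H](CC(=O)OC)c1c(OCC=C(C)C)c2C(=O)[C@@H](C)[C@@H](C)Oc2c(C[C@@H](CC=C(C)C)C(C)=C)c1OC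
F4 | step 13 | methyl (3R)-3-{(2R,3S,8S)-7-methoxy-2,3-dimethyl-8-[(2R)-5-methyl-2-(prop-1-en-2-yl)hex-4-en-1-yl]-8-(3-methylbut-2-en-1-yl)-4,5-dioxo-3,4,5,8-tetrahydro-2H-chromen-6-yl}hexanoate | C=C(C)[C@H](CC=C(C)C)C[C@@]1(CC=C(C)C)C(OC)=C([C@H](CCC)CC(=O)OC)C(=O)C2=C1O[C@H](C)[C@H](C)C2=O
F5 | step 13 | methyl (3R)-3-{(2R,3S,8R)-7-methoxy-2,3-dimethyl-8-[(2R)-5-methyl-2-(prop-1-en-2-yl)hex-4-en-1-yl]-8-(3-methylbut-2-en-1-yl)-4,5-dioxo-3,4,5,8-tetrahydro-2H-chromen-6-yl}hexanoate (C8 epimer of F4) | C=C(C)[C@H](CC=C(C)C)C[C@]1(CC=C(C)C)C(OC)=C([C@H](CCC)CC(=O)OC)C(=O)C2=C1O[C@H](C)[C@H](C)C2=O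
F6 | step 14 | (4R,8R,9S)-6-bromo-5-hydroxy-8,9-dimethyl-4-propyl-3,4,8,9-tetrahydro-2H,10H-pyrano[2,3-f]chromene-2,10-dione | CCC[C@@H]1CC(=O)Oc2c3C(=O)[C@@H](C)[C@@H](C)Oc3c(Br)c(O)c21
F7 | step 14 | (4R,8R,9S)-5-hydroxy-8,9-dimethyl-6-[(2R)-5-methyl-2-(prop-1-en-2-yl)hex-4-en-1-yl]-4-propyl-3,4,8,9-tetrahydro-2H,10H-pyrano[2,3-f]chromene-2,10-dione | CCC[C@@H]1CC(=O)Oc2c3C(=O)[C@@H](C)[C@@H](C)Oc3c(C[C@@H](CC=C(C)C)C(C)=C)c(O)c21
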